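The route disconnects two C–O bonds of ring A at once: the diaryl ether bond at C6 and the bond from C1 to its oxygen. C6 and C1 are neighbours, and C1 has the C2 bromine on its other side, so a 3,5-dibromobenzyne with the triple bond between C6 and C1 is the hidden building block. In one flask the ring B aryloxide should add at C6 and the arylmagnesium left at C1 is borylated and oxidised, which joins both rings and places the C1 oxygen with all three bromines already present. The aryne precursor is 2,4-dibromo-6-iodophenyl 4-chlorobenzenesulfonate; its partner is the chloromagnesium salt of 2-(benzyloxy)-4-bromophenol.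

Key step: step 4

Remark on the chemistry: atoms are numbered as in the target (ring A: C1 OMe, C2 Br, C4 Br, C6 O-aryl; ring B: C1' ether oxygen, C2' OH, C4' Br). The target has no stereocentre. The 4-chlorobenzenesulfonate is kept as the leaving group because its 2-magnesiated form should survive at −78 °C, so the exchange is complete and no free i-PrMgCl remains when the aryne is released on warming. The aryloxide is pre-formed and used in excess. Compounds 1, 3 and 5 and all reagents are assumed to be purchasable.

Step 1
Reactants: 1 2,4-dibromophenol
Product: 2 2,4-dibromo-6-iodophenol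
Conditions: NIS, p-TsOH·H2O (cat.), MeCN, rt
Reagents that add atoms: N-iodosuccinimide, O=C1CCC(=O)N1I
Why: Electrophilic aromatic iodination: the hydroxyl directs the iodine electrophile to C6, the only free ortho or para position, and the acid catalyst activates NIS enough for this halogen-deactivated phenol.

Step 2
Reactants: 2 2,4-dibromo-6-iodophenol; 3 4-chlorobenzenesulfonyl chloride
Product: 4 2,4-dibromo-6-iodophenyl 4-chlorobenzenesulfonate
Conditions: K2CO3, acetone, 50 °C
Reagents that add atoms: none
Why: O-Sulfonylation of a phenoxide: carbonate ionises the acidic trihalophenol fully and its oxygen, the only nucleophilic site, attacks the sulfonyl chloride.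

Step 3
Reactants: 5 2-(benzyloxy)phenol
Product: 6 2-(benzyloxy)-4-bromophenol
Conditions: NBS, MeCN, 0 °C → rt
Reagents that add atoms: N-bromosuccinimide, O=C1CCC(=O)N1Br
Why: Electrophilic aromatic bromination: the free hydroxyl is a stronger activator than the benzyloxy group, so one equivalent of NBS in a polar solvent at low temperature should brominate mainly para to it, as is usual for 2-alkoxyphenols.

Step 4
Reactants: 4 2,4-dibromo-6-iodophenyl 4-chlorobenzenesulfonate; 6 2-(benzyloxy)-4-bromophenol
Product: 12 2-[2-(benzyloxy)-4-bromophenoxy]-4,6-dibromophenol, via chloromagnesium aryloxide 7 (not isolated), via magnesiated sulfonate 8 (not isolated), via 3,5-dibromobenzyne 9 (not isolated), via arylmagnesium adduct 10 (not isolated), via dimethyl arylboronate 11 (not isolated)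
Conditions: 6 (1.5 equiv), i-PrMgCl, THF, −20 °C; 4, then i-PrMgCl, −78 → 0 °C; B(OMe)3, −78 → 0 °C; 30% H2O2, AcOH, 0 °C → rt
Reagents that add atoms: hydrogen peroxide, OO; for the intermediates 7, 8, 10 and 11 only: isopropylmagnesium chloride, CC(C)[Mg]Cl; trimethyl borate, COB(OC)OC
Why: Proposed new method: i-PrMgCl first deprotonates 6 to aryloxide 7, then exchanges the C6 iodine of 4 (faster than either bromine at −78 °C) to give 8, which on warming expels the neighbouring sulfonate to form the C6≡C1 aryne 9; 7 adds through oxygen at C6 to give arylmagnesium 10, which B(OMe)3 converts into boronate 11 and H2O2 oxidises with aryl migration from boron to oxygen, creating the C1–O bond of 12. The closest known reaction type is the three-component coupling in which arynes released from 2-iodoaryl arenesulfonates by iodine–magnesium exchange add magnesium thiolates or amides and the new arylmagnesium is trapped by an electrophile; the O-arylation of phenoxides by 3-haloarynes and the borylation–oxidation of aryl Grignard reagents to phenols are known separately. No ring is closed and no stereocentre is created. The step needs regioselective addition across C6≡C1, and the C2 bromine secures it: its inductive pull distorts the aryne so that C6 is the more electrophilic terminus and stabilises the carbanion developing at C1, a bias expected to override the weak opposite preference of the C4 bromine. It also needs the aryloxide to outrun other aryne consumers, which the excess of 7 and the absence of free i-PrMgCl at the moment of aryne release should favour, and it needs the ortho-bromo arylmagnesium 10 to keep its bromide, which is why the mixture is not warmed above 0 °C before the borate is added.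

Step 5
Reactants: 12 2-[2-(benzyloxy)-4-bromophenoxy]-4,6-dibromophenol
Product: 13 1-[2-(benzyloxy)-4-bromophenoxy]-3,5-dibromo-2-methoxybenzene
Conditions: MeI, K2CO3, DMF, rt
Reagents that add atoms: iodomethane, CI
Why: Williamson ether synthesis: the acidic C1 phenol is the only ionisable group, and the small electrophile MeI should reach the phenoxide oxygen despite its two ortho substituents.

Step 6
Reactants: 13 1-[2-(benzyloxy)-4-bromophenoxy]-3,5-dibromo-2-methoxybenzene
Product: 14 5-bromo-2-(3,5-dibromo-2-methoxyphenoxy)phenol
Conditions: BCl3, C6HMe5, CH2Cl2, −78 °C; then H2O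
Reagents that add atoms: none
Why: Lewis-acid cleavage of an aryl benzyl ether: BCl3 coordinates the benzylic ether oxygen and the benzyl cation is captured by pentamethylbenzene (Friedel–Crafts scavenging), which at −78 °C should leave the aryl methyl ether, the diaryl ether and the three C–Br bonds untouched.

Compound list
1 | 2,4-dibromophenol | Oc1ccc(Br)cc1Br | starting material
2 | 2,4-dibromo-6-iodophenol | Oc1c(Br)cc(Br)cc1I | intermediate
3 | 4-chlorobenzenesulfonyl chloride | O=S(=O)(Cl)c1ccc(Cl)cc1 | starting material
4 | 2,4-dibromo-6-iodophenyl 4-chlorobenzenesulfonate | O=S(=O)(Oc1c(Br)cc(Br)cc1I)c1ccc(Cl)cc1 | intermediate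
5 | 2-(benzyloxy)phenol | Oc1ccccc1OCc1ccccc1 | starting material
6 | 2-(benzyloxy)-4-bromophenol | Oc1ccc(Br)cc1OCc1ccccc1 | intermediate
7 | chloromagnesium 2-(benzyloxy)-4-bromophenoxide | Cl[Mg]Oc1ccc(Br)cc1OCc1ccccc1 | intermediate
8 | [3,5-dibromo-2-(4-chlorobenzenesulfonyloxy)phenyl]magnesium chloride | Cl[Mg]c1cc(Br)cc(Br)c1OS(=O)(=O)c1ccc(Cl)cc1 | intermediate
9 | 3,5-dibromobenzyne (3,5-dibromo-1,2-didehydrobenzene) | BrC1=CC(Br)=CC#C1 | intermediate
10 | {2-[2-(benzyloxy)-4-bromophenoxy]-4,6-dibromophenyl}magnesium chloride | Cl[Mg]c1c(Br)cc(Br)cc1Oc1ccc(Br)cc1OCc1ccccc1 | intermediate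
11 | dimethyl {2-[2-(benzyloxy)-4-bromophenoxy]-4,6-dibromophenyl}boronate | COB(OC)c1c(Br)cc(Br)cc1Oc1ccc(Br)cc1OCc1ccccc1 | intermediate
12 | 2-[2-(benzyloxy)-4-bromophenoxy]-4,6-dibromophenol | Oc1c(Br)cc(Br)cc1Oc1ccc(Br)cc1OCc1ccccc1 | intermediate
13 | 1-[2-(benzyloxy)-4-bromophenoxy]-3,5-dibromo-2-methoxybenzene | COc1c(Br)cc(Br)cc1Oc1ccc(Br)cc1OCc1ccccc1 | intermediate
14 | 5-bromo-2-(3,5-dibromo-2-methoxyphenoxy)phenol | COc1c(Br)cc(Br)cc1Oc1ccc(Br)cc1O | target

Total step count: 6
Longest linear sequence: 5 steps (steps 1, 2, 4, 5, 6)

Three steps most likely to fail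

First risk, step 4: the aryloxide may add to the aryne too slowly, so that the aryne is consumed by arylmagnesium species or by the sulfonate anion; the magnesiated sulfonate may also be attacked at sulfur or shift its sulfonyl group from oxygen to carbon instead of releasing the aryne, and the ortho-bromo arylmagnesium may lose bromide before it is borylated. The fallback uses known chemistry, sets out from compound 6 and comes back to the route at compound 12. The potassium salt of 6, formed with K2CO3 in DMF at 80 °C, displaces the fluoride of purchased 2,4-dibromo-6-fluorobenzaldehyde F1 by nucleophilic aromatic substitution, since fluoride ortho to the formyl group should leave far faster than either bromide. This should give 2-[2-(benzyloxy)-4-bromophenoxy]-4,6-dibromobenzaldehyde F2 as the diaryl ether. Baeyer–Villiger oxidation with mCPBA in CH2Cl2, in which the aryl group with its ortho aryloxy donor migrates, should give 2-[2-(benzyloxy)-4-bromophenoxy]-4,6-dibromophenyl formate F3 and methanolysis with K2CO3 in MeOH then releases 12. The positions of both oxygens and both bromines of ring A are fixed by the purchased aldehyde.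

Second risk, step 6: the Lewis acid may also cleave the twisted C1 methyl ether, which is flanked by two ortho substituents, or the benzyl cation may be transferred to an arene carbon of the substrate instead of the scavenger. The fallback changes the ring B protecting group to an acetal that is removed by acid solvolysis; it sets out from compound 4 and comes back to the route at compound 14. Purchased 2-(methoxymethoxy)phenol F4 is brominated with NBS in MeCN at 0 °C to 4-bromo-2-(methoxymethoxy)phenol F5 with the bromine para to the hydroxyl. Under the conditions of the key step its salt chloromagnesium 4-bromo-2-(methoxymethoxy)phenoxide F6 adds to aryne 9 released from 4 and should give {2,4-dibromo-6-[4-bromo-2-(methoxymethoxy)phenoxy]phenyl}magnesium chloride F7 as the adduct. This is borylated with B(OMe)3 to dimethyl {2,4-dibromo-6-[4-bromo-2-(methoxymethoxy)phenoxy]phenyl}boronate F8 and oxidised with H2O2 to 2,4-dibromo-6-[4-bromo-2-(methoxymethoxy)phenoxy]phenol F9 in the same flask. MeI and K2CO3 in DMF give 1,5-dibromo-3-[4-bromo-2-(methoxymethoxy)phenoxy]-2-methoxybenzene F10 and HCl in MeOH at 40 °C then removes the acetal to give 14; aryl methyl ethers and aryl bromides are inert to these conditions.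

Third risk, step 3: bromination may also take place para to the benzyloxy group or a second time ortho to the hydroxyl, which would give isomers that are hard to separate from 6. The fallback fixes the bromine position in a purchased arene and creates the hydroxyl instead. Because compound 5 is itself a starting material, the fallback sets out from purchased 4-bromo-2-hydroxybenzaldehyde F11 in place of compound 5 and comes back to the route at compound 6. O-Benzylation with BnBr and K2CO3 in DMF gives 2-(benzyloxy)-4-bromobenzaldehyde F12 as the benzyl ether. Baeyer–Villiger oxidation with mCPBA in CH2Cl2 gives 2-(benzyloxy)-4-bromophenyl formate F13 and methanolysis with K2CO3 in MeOH gives 6 with the hydroxyl para to bromine by construction.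

Further compounds
F1 | step 4 | 2,4-dibromo-6-fluorobenzaldehyde | O=Cc1c(F)cc(Br)cc1Br
F2 | step 4 | 2-[2-(benzyloxy)-4-bromophenoxy]-4,6-dibromobenzaldehyde | O=Cc1c(Br)cc(Br)cc1Oc1ccc(Br)cc1OCc1ccccc1
F3 | step 4 | 2-[2-(benzyloxy)-4-bromophenoxy]-4,6-dibromophenyl formate | O=COc1c(Br)cc(Br)cc1Oc1ccc(Br)cc1OCc1ccccc1
F4 | step 6 | 2-(methoxymethoxy)phenol | COCOc1ccccc1O
F5 | step 6 | 4-bromo-2-(methoxymethoxy)phenol | COCOc1cc(Br)ccc1O
F6 | step 6 | chloromagnesium 4-bromo-2-(methoxymethoxy)phenoxide | COCOc1cc(Br)ccc1O[Mg]Cl
F7 | step 6 | {2,4-dibromo-6-[4-bromo-2-(methoxymethoxy)phenoxy]phenyl}magnesium chloride | COCOc1cc(Br)ccc1Oc1cc(Br)cc(Br)c1[Mg]Cl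
F8 | step 6 | dimethyl {2,4-dibromo-6-[4-bromo-2-(methoxymethoxy)phenoxy]phenyl}boronate | COCOc1cc(Br)ccc1Oc1cc(Br)cc(Br)c1B(OC)OC
F9 | step 6 | 2,4-dibromo-6-[4-bromo-2-(methoxymethoxy)phenoxy]phenol | COCOc1cc(Br)ccc1Oc1cc(Br)cc(Br)c1O
F10 | step 6 | 1,5-dibromo-3-[4-bromo-2-(methoxymethoxy)phenoxy]-2-methoxybenzene | COCOc1cc(Br)ccc1Oc1cc(Br)cc(Br)c1OC
F11 | step 3 | 4-bromo-2-hydroxybenzaldehyde | O=Cc1ccc(Br)cc1O
F12 | step 3 | 2-(benzyloxy)-4-bromobenzaldehyde | O=Cc1ccc(Br)cc1OCc1ccccc1
F13 | step 3 | 2-(benzyloxy)-4-bromophenyl formate | O=COc1ccc(Br)cc1OCc1ccccc1
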